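**Retrosynthetic overview**
- Last disconnection: the C10–C11 bond. The γ-lactone ring, the C10 stereocentre and the E-benzylidene all come from one photocatalytic C–H cycloisomerisation of a C8-O aryl-propiolate ester.
- The ester is disconnected to a tertiary allylic alcohol plus 3-(4-acetoxyphenyl)propiolic acid; the acid comes from 4-iodophenyl acetate and propiolic acid.
- The C8–O bond (spiro centre, with the alkene moving from C7=C8 to C6=C7) comes from a singlet-oxygen ene photooxygenation of 1,10-anhydrogenipin.
- 1,10-Anhydrogenipin comes from genipin by intramolecular acetalisation.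
- Ring order: the dihydropyran and cyclopentene rings are bought in genipin; then the tetrahydrofuran acetal ring; then the C8–O spiro centre; the γ-lactone is closed last.

Assumption: natural (+)-genipin is taken as a commercial chiral-pool material; its C5/C9 configuration matches the target SMILES (checked atom by atom). Iridoid numbering is used throughout: C1 acetal carbon, C3=C4 enol ether, C5/C9 ring fusion, C6–C7–C8 cyclopentene, C10 the carbon on C8, C11/C12 the lactone α-carbon and carbonyl.

**Step 1**
Reactants: 1, (+)-genipin [methyl (1R,4aS,7aS)-1-hydroxy-7-(hydroxymethyl)-1,4a,5,7a-tetrahydrocyclopenta[c]pyran-4-carboxylate]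
Product: 2, 1,10-anhydrogenipin (tricyclic acetal: the C10 oxygen is bonded to C1, giving the tetrahydrofuran ring C1–O–C10–C8–C9; C7=C8 retained; H-1, H-5 and H-9 all cis)
Conditions: PPTS (10 mol %), 4 Å MS, ClCH2CH2Cl (0.02 M), 60 °C
Reagents that add atoms: none
Why: Acid-catalysed dehydrative intramolecular acetalisation of the C1 lactol by the C10 allylic hydroxyl; the C1 oxocarbenium can only be captured by the tethered oxygen on the face of C8, so C1 is set (inverted relative to genipin) by ring constraint, and C5/C9 are untouched.

**Step 2**
Reactants: 2, 1,10-anhydrogenipin; molecular oxygen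
Product: 3, the C8 tertiary allylic alcohol of the 1,10-anhydro tricycle (OH on C8 cis to H-9, C10 on the opposite face, alkene now C6=C7)
Conditions: O2, TPP (0.5 mol %), CH2Cl2, white LEDs, −10 °C; then PPh3 (1.2 equiv), −10 °C → rt
Reagents that add atoms: dioxygen, O=O (one oxygen is retained as the C8 hydroxyl)
Why: Schenck ene reaction of photogenerated singlet oxygen on the strained trisubstituted C7=C8 alkene, followed by phosphine reduction of the hydroperoxide; O2 attacks C8 from the open convex face (the face of H-9) and removes the syn H-6, which sets the C8 stereocentre, and this regiochemistry is favoured because H-9 abstraction would give a highly strained ring-fusion alkene and the C10 hydrogens geminal to oxygen are poor ene donors.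

**Step 3**
Reactants: 4, 4-iodophenyl acetate; 5, propiolic acid
Product: 6, 3-(4-acetoxyphenyl)prop-2-ynoic acid
Conditions: Pd(PPh3)4 (2.5 mol %), DBU (2.4 equiv), dry DMSO, 30 °C; cold aq. citric acid work-up
Reagents that add atoms: propiolic acid (5), C#CC(=O)O; 4-iodophenyl acetate (4), CC(=O)Oc1ccc(I)cc1
Why: Copper-free Sonogashira-type coupling of an aryl iodide with propiolic acid, which at near-ambient temperature gives the arylpropiolic acid without decarboxylation; the aryl acetate survives the anhydrous, non-nucleophilic base.

**Step 4**
Reactants: 3, C8 tertiary allylic alcohol; 6, 3-(4-acetoxyphenyl)prop-2-ynoic acid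
Product: 7, the C8 3-(4-acetoxyphenyl)propiolate ester of 3 (C8–O–C(=O)–C≡C–C6H4-4-OAc, otherwise unchanged)
Conditions: 6, 2,4,6-Cl3C6H2COCl, Et3N, THF, 0 °C; then 3, DMAP (0.2 equiv), PhMe, 0 °C → rt
Reagents that add atoms: 3-(4-acetoxyphenyl)prop-2-ynoic acid (6), CC(=O)Oc1ccc(cc1)C#CC(=O)O
Why: Yamaguchi mixed-anhydride esterification of the only free hydroxyl, which sits on the exposed convex face; the C–O bond of the alcohol is not broken, so C8 keeps its configuration, and the mild amine conditions leave the aryl acetate and the β-alkoxyacrylate intact.

**Step 5**
Reactants: 7, C8 aryl-propiolate ester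
Product: 8, 3-O-acetylprismatomerin (target)
Conditions: (n-Bu4N)4[W10O32] (TBADT, 5 mol %), degassed MeCN (0.02 M), 390 nm LEDs, 20 °C, stopped at about 80 % conversion; then, only if some Z isomer is present, I2 (5 mol %), CH2Cl2, visible light, rt
Reagents that add atoms: none (isomerisation of 7)
Why: Proposed new method: a decatungstate-photocatalysed intramolecular C(sp3)–H hydroalkylation (5-exo-dig cycloisomerisation) of a tethered aryl ynoate — the excited, electrophilic polyoxotungstate abstracts a hydridic ether α-hydrogen at C10; the nucleophilic α-oxyalkyl radical adds to the ynoate α-carbon C11 (the regiochemistry known for radical additions to 3-arylpropiolates, giving an aryl-stabilised vinyl radical); back hydrogen-atom transfer from the reduced catalyst on the open carbonyl side gives the E-benzylidene and turns the catalyst over; the C10 stereocentre is fixed because the new γ-lactone must be cis-fused to the tetrahydrofuran ring, so C11 bonds on the face carrying the C8–O; off-cycle radicals at C1 or C5 have no acceptor in reach and should revert by back-transfer; the closest known reactions are decatungstate C–H Giese hydroalkylation of electron-poor π-systems by ethers and tin-mediated 5-exo-dig cyclisations of 2-haloethyl alkynoates to α-alkylidene-γ-butyrolactones.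

**Compound list**
1 | (+)-genipin | COC(=O)C1=CO[C@@H](O)[C@@H]2C(CO)=CC[C@H]12 | starting material
2 | 1,10-anhydrogenipin | COC(=O)C1=CO[C@@H]2OCC3=CC[C@H]1[C@H]23 | intermediate
3 | C8 tertiary allylic alcohol (8-OH cis to H-9, C6=C7) of the 1,10-anhydro tricycle | COC(=O)C1=CO[C@@H]2OC[C@]3(O)C=C[C@H]1[C@H]23 | intermediate
4 | 4-iodophenyl acetate | CC(=O)Oc1ccc(I)cc1 | starting material
5 | propiolic acid | C#CC(=O)O | starting material
6 | 3-(4-acetoxyphenyl)prop-2-ynoic acid | CC(=O)Oc1ccc(cc1)C#CC(=O)O | intermediate
7 | C8 3-(4-acetoxyphenyl)propiolate ester of 3 | COC(=O)C1=CO[C@@H]2OC[C@]3(OC(=O)C#Cc4ccc(OC(C)=O)cc4)C=C[C@H]1[C@H]23 | intermediate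
8 | 3-O-acetylprismatomerin | COC(=O)C1=CO[C@@H]2O[C@H]3/C(=C\c4ccc(OC(C)=O)cc4)C(=O)O[C@]34C=C[C@H]1[C@H]24 | target

**Step count**
Total steps: 5. Longest linear sequence: 4 (steps 1, 2, 4, 5 from genipin).

**Three steps most likely to fail**
1. Step 5 (proposed new C–H cycloisomerisation).
 - Risks: hydrogen abstraction at the C1 acetal or the doubly allylic C5 instead of C10 (possible alkene migration); slow cyclisation through the minor s-trans ester rotamer; Z/E mixtures; re-abstraction of the new C10–H in the product.
 - Fallback (known chemistry): give up the C–H functionalisation and use the polar, biomimetic SN2′ endgame known for plumericin-type lactones. From 1-O-methyl-10-O-TBS-genipin: ene/reduction to the C8 alcohol, C8-O-phosphonoacetate, desilylation and oxidation to the C10 aldehyde, intramolecular Horner–Wadsworth–Emmons to the spiro-butenolide, α-(hydroxybenzyl)ation with 4-acetoxybenzaldehyde (thiolate Michael–aldol–sulfoxide elimination), then acid-triggered attack of the freed C1–OH on C10 with allylic loss of the activated benzylic oxygen, which closes the tetrahydrofuran ring and gives the E-benzylidene.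
2. Step 2 (singlet-oxygen ene).
 - Risks: competing oxygen delivery to C7 (abstraction of a C10 hydrogen), or lability of the tertiary allylic hydroperoxide.
 - Fallback: non-photochemical epoxide route to the same alcohol 3. Buffered mCPBA epoxidation of 2 on the convex face, PhSeNa opening at the less hindered C7, then H2O2 oxidation and selenoxide syn-elimination away from the carbinol.
3. Step 4 (acylation of the hindered tertiary allylic alcohol).
 - Risks: slow acylation, DMAP addition to the ynoate, or ionisation of the tertiary allylic ester.
 - Fallback: build the aryl ynoate on the substrate instead. Acylate 3 with small, unhindered propiolic acid (DCC, CH2Cl2, −20 °C, no DMAP), then couple the terminal ynoate with 4-iodophenyl acetate by Sonogashira reaction to reach 7.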